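**Strategy.** Ring numbering: C1 = ketone carbon, C2 = C–CH2OH, C3 = vinylic CH, C4 = C–O-propanoyl, C5 = C–isopropyl, C6 = C–O-enoyl. The cyclohexenone ring is cut into its C1(=O)–C6(O) edge, which is glyoxal, and the four-carbon arc C2–C5. That arc is an acyclic chain ending in an alkenyl iodide (C2) and an allylic chloride (C5); its only stereocentre, the C4 carbinol, comes from a catalytic asymmetric alkynylation. In one chromium(II)/nickel operation the allyl terminus adds to one aldehyde of glyoxal (C5–C6, with C4 relaying its configuration to C5 and C6) and the alkenyl terminus then closes the ring on the other aldehyde (C1–C2). Oxidation at C1, acylations, isopropenyl hydrogenation and desilylation finish the target.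

Key step: step 5

Remark: the ProPhenol antipode in step 1 is the one that delivers the (4R)-carbinol, and glyoxal 8 is used as the anhydrous monomer, freshly released from its commercial trimer dihydrate over P2O5.

Step 1
Reactants: 1 3-methylbut-2-enal; 2 tert-butyldimethyl(prop-2-yn-1-yloxy)silane
Product: 3 (4R)-1-[(tert-butyldimethylsilyl)oxy]-6-methylhept-5-en-2-yn-4-ol
Conditions: Me2Zn (3 equiv), ProPhenol (20 mol %), Ph3PO (40 mol %), toluene, 4 °C
Reagents that add atoms: none
Why: Dinuclear zinc–ProPhenol catalysed enantioselective alkynylation of an α,β-unsaturated aldehyde (Trost alkynylation), in which the chiral Zn2 pocket delivers the alkynylzinc to one face of the aldehyde and so sets C4, the only stereocentre that is not relayed later.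

Step 2
Reactants: 3 (4R)-1-[(tert-butyldimethylsilyl)oxy]-6-methylhept-5-en-2-yn-4-ol
Product: 5 (2Z,4R)-1-[(tert-butyldimethylsilyl)oxy]-2-iodo-6-methylhepta-2,5-dien-4-ol, via cyclic alkenylalanate 4 (not isolated)
Conditions: Red-Al (1.5 equiv), THF, 0 → 25 °C; then I2, −78 → 0 °C
Reagents that add atoms: iodine, II
Why: Hydroxyl-directed trans-hydroalumination of the propargylic alcohol puts hydride on C3 and aluminium on C2 inside a five-membered oxa-aluminacycle, and iodinolysis with retention should give the (Z)-2-iodoalkene with iodine cis to C4, the geometry the later ring closure needs.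

Step 3
Reactants: 5 (2Z,4R)-1-[(tert-butyldimethylsilyl)oxy]-2-iodo-6-methylhepta-2,5-dien-4-ol
Product: 6 tert-butyl{[(2Z,4R)-2-iodo-4-[(4-methoxyphenyl)methoxy]-6-methylhepta-2,5-dien-1-yl]oxy}dimethylsilane
Conditions: NaH, PMBCl, Bu4NI (cat.), THF/DMF, 0 → 25 °C
Reagents that add atoms: 4-methoxybenzyl chloride, COc1ccc(CCl)cc1
Why: Williamson etherification of the sodium alkoxide; an ether rather than an ester is placed on O4 so that no acyloxy leaving group sits next to the allylmetal of step 5 and so that only the C1 carbinol is a free allylic alcohol in step 6.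

Step 4
Reactants: 6 tert-butyl{[(2Z,4R)-2-iodo-4-[(4-methoxyphenyl)methoxy]-6-methylhepta-2,5-dien-1-yl]oxy}dimethylsilane
Product: 7 tert-butyl{[(2Z,4S,5RS)-5-chloro-2-iodo-4-[(4-methoxyphenyl)methoxy]-6-methylhepta-2,6-dien-1-yl]oxy}dimethylsilane (C4 unchanged in space; the descriptor changes by CIP priority only)
Conditions: NCS (1.1 equiv), PhSeCl (10 mol %), CH2Cl2, 25 °C
Reagents that add atoms: N-chlorosuccinimide, O=C1CCC(=O)N1Cl
Why: Selenium-catalysed ene-type allylic chlorination (Sharpless–Hori) should attack the electron-rich isopropylidene alkene and not the iodoalkene, giving the transposed allylic chloride; its C5 configuration and halide regiochemistry do not matter because both are erased in the allylchromium of step 5.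

Step 5
Reactants: 7 tert-butyl{[(2Z,4S,5RS)-5-chloro-2-iodo-4-[(4-methoxyphenyl)methoxy]-6-methylhepta-2,6-dien-1-yl]oxy}dimethylsilane; 8 glyoxal
Product: 11 (1R,2RS,5S,6R)-3-{[(tert-butyldimethylsilyl)oxy]methyl}-5-[(4-methoxyphenyl)methoxy]-6-(prop-1-en-2-yl)cyclohex-3-ene-1,2-diol, via allylchromium dichloride 9 (not isolated), via hydroxy aldehyde 10 (not isolated)
Conditions: CrCl2 (8 equiv), NiCl2 (2 mol %), glyoxal (5 equiv), THF/DMF 4:1, 0 → 25 °C, slow addition of 7
Reagents that add atoms: none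
Why: Two Cr(II) reduce the allylic C–Cl bond to the (E)-allylchromium(III) 9, which adds through its γ-carbon C5 to one aldehyde of glyoxal in a closed chair transition state (C5–C6), and Ni(0)-catalysed activation of the C–I bond with transmetalation to chromium then lets the C2 alkenylchromium add to the second, now tethered aldehyde of 10 (C1–C2). The closest known reaction types are the Nozaki–Hiyama allylation of aldehydes and the intramolecular Nozaki–Hiyama–Kishi alkenylation of ω-formyl alkenyl iodides, here run in sequence on a dialdehyde. The carbocycle closes in the 6-exo-trig mode, the alkenyl carbon attacking a C=O that is exocyclic to the new ring. C6 is set relative to C5 by the chair (E-allyl, both substituents equatorial, anti adduct, which is 5,6-trans in the ring); C5 is set by C4, because A(1,3) strain with the β-methyl holds H-4 in the allyl plane and the aldehyde should bond anti to the bulky iodoalkenyl arm with the ether oxygen outside, giving the 4,5-cis relation; C1 forms as a mixture and is removed in step 6. The step needs the allyl terminus to react before the alkenyl terminus and each glyoxal to be used by one substrate molecule only: the first is secured by the fast, nickel-independent reduction of the allylic chloride against the slow nickel-dependent C–I activation, the second by excess glyoxal and slow addition of 7, after which ring closure is intramolecular. Ethers next to an allylchromium, silyl ethers and the PMB group are tolerated by these reagents.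

Step 6
Reactants: 11 (1R,2RS,5S,6R)-3-{[(tert-butyldimethylsilyl)oxy]methyl}-5-[(4-methoxyphenyl)methoxy]-6-(prop-1-en-2-yl)cyclohex-3-ene-1,2-diol
Product: 12 (4S,5R,6R)-2-{[(tert-butyldimethylsilyl)oxy]methyl}-6-hydroxy-4-[(4-methoxyphenyl)methoxy]-5-(prop-1-en-2-yl)cyclohex-2-en-1-one
Conditions: activated MnO2 (20 equiv), CH2Cl2, 25 °C
Reagents that add atoms: none
Why: Chemoselective MnO2 oxidation of the allylic C1 carbinol, on which both C1 epimers converge, while the non-allylic C6 hydroxyl and the PMB ether should stay untouched.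

Step 7
Reactants: 13 2-[(tert-butyldimethylsilyl)oxy]acetaldehyde; 14 ethyl 2-(triphenyl-λ5-phosphanylidene)propanoate
Product: 15 ethyl (2E)-4-[(tert-butyldimethylsilyl)oxy]-2-methylbut-2-enoate
Conditions: CH2Cl2, 25 °C
Reagents that add atoms: none
Why: Wittig olefination with a stabilised α-methyl ylide, which should give the (E)-trisubstituted enoate.

Step 8
Reactants: 15 ethyl (2E)-4-[(tert-butyldimethylsilyl)oxy]-2-methylbut-2-enoate
Product: 16 (2E)-4-[(tert-butyldimethylsilyl)oxy]-2-methylbut-2-enoic acid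
Conditions: LiOH·H2O, THF/MeOH/H2O, 0 → 25 °C; then 1 M HCl to pH 4
Reagents that add atoms: lithium hydroxide, [Li+].[OH-]
Why: Saponification of the ethyl ester under conditions that a primary TBS ether should survive and that leave the (E)-enoate geometry unchanged.

Step 9
Reactants: 12 (4S,5R,6R)-2-{[(tert-butyldimethylsilyl)oxy]methyl}-6-hydroxy-4-[(4-methoxyphenyl)methoxy]-5-(prop-1-en-2-yl)cyclohex-2-en-1-one; 16 (2E)-4-[(tert-butyldimethylsilyl)oxy]-2-methylbut-2-enoic acid
Product: 17 (1R,5S,6S)-3-{[(tert-butyldimethylsilyl)oxy]methyl}-5-[(4-methoxyphenyl)methoxy]-2-oxo-6-(prop-1-en-2-yl)cyclohex-3-en-1-yl (2E)-4-[(tert-butyldimethylsilyl)oxy]-2-methylbut-2-enoate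
Conditions: EDC·HCl, DMAP, CH2Cl2, 0 → 25 °C
Reagents that add atoms: none
Why: Steglich esterification of the only free hydroxyl (O6), with retention at C6 because the C–O bond is not touched.

Step 10
Reactants: 17 (1R,5S,6S)-3-{[(tert-butyldimethylsilyl)oxy]methyl}-5-[(4-methoxyphenyl)methoxy]-2-oxo-6-(prop-1-en-2-yl)cyclohex-3-en-1-yl (2E)-4-[(tert-butyldimethylsilyl)oxy]-2-methylbut-2-enoate
Product: 18 (1R,5S,6S)-3-{[(tert-butyldimethylsilyl)oxy]methyl}-5-[(4-methoxyphenyl)methoxy]-2-oxo-6-(propan-2-yl)cyclohex-3-en-1-yl (2E)-4-[(tert-butyldimethylsilyl)oxy]-2-methylbut-2-enoate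
Conditions: H2 (1 atm), RhCl(PPh3)3 (10 mol %), benzene/EtOH 1:1, 25 °C
Reagents that add atoms: none
Why: Homogeneous hydrogenation with Wilkinson's catalyst should reduce the unhindered 1,1-disubstituted isopropenyl alkene and leave the trisubstituted enone and enoate alkenes (the carvone to carvotanacetone selectivity); no stereocentre is created.

Step 11
Reactants: 18 (1R,5S,6S)-3-{[(tert-butyldimethylsilyl)oxy]methyl}-5-[(4-methoxyphenyl)methoxy]-2-oxo-6-(propan-2-yl)cyclohex-3-en-1-yl (2E)-4-[(tert-butyldimethylsilyl)oxy]-2-methylbut-2-enoate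
Product: 19 (1R,5S,6S)-3-{[(tert-butyldimethylsilyl)oxy]methyl}-5-hydroxy-2-oxo-6-(propan-2-yl)cyclohex-3-en-1-yl (2E)-4-[(tert-butyldimethylsilyl)oxy]-2-methylbut-2-enoate
Conditions: DDQ (1.5 equiv), CH2Cl2/pH 7 buffer 10:1, 0 → 25 °C
Reagents that add atoms: none
Why: Oxidative PMB cleavage by DDQ (benzylic hydride abstraction, then hydrolysis of the oxocarbenium ion) should free O4 without touching the esters, silyl ethers or the electron-poor alkenes.

Step 12
Reactants: 19 (1R,5S,6S)-3-{[(tert-butyldimethylsilyl)oxy]methyl}-5-hydroxy-2-oxo-6-(propan-2-yl)cyclohex-3-en-1-yl (2E)-4-[(tert-butyldimethylsilyl)oxy]-2-methylbut-2-enoate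
Product: 20 (1S,5R,6S)-5-{[(2E)-4-[(tert-butyldimethylsilyl)oxy]-2-methylbut-2-enoyl]oxy}-3-{[(tert-butyldimethylsilyl)oxy]methyl}-4-oxo-6-(propan-2-yl)cyclohex-2-en-1-yl propanoate
Conditions: (EtCO)2O, pyridine, DMAP (cat.), CH2Cl2, 0 → 25 °C
Reagents that add atoms: propanoic anhydride, CCC(=O)OC(=O)CC
Why: DMAP-catalysed acylation of the secondary allylic O4 with retention; acyl migration is not expected because O4 and O6 are trans-1,3 on the ring and O6 is already acylated.

Step 13
Reactants: 20 (1S,5R,6S)-5-{[(2E)-4-[(tert-butyldimethylsilyl)oxy]-2-methylbut-2-enoyl]oxy}-3-{[(tert-butyldimethylsilyl)oxy]methyl}-4-oxo-6-(propan-2-yl)cyclohex-2-en-1-yl propanoate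
Product: 21 (1S,5R,6S)-5-{[(2E)-4-hydroxy-2-methylbut-2-enoyl]oxy}-3-(hydroxymethyl)-4-oxo-6-(propan-2-yl)cyclohex-2-en-1-yl propanoate (CNP0285949.1)
Conditions: HF·pyridine, THF/pyridine, 0 → 25 °C
Reagents that add atoms: none
Why: Fluoride cleavage of both primary TBS ethers under buffered, weakly acidic conditions that should avoid base-induced acyl migration or epimerisation at C6.

**Compound list**

1 | 3-methylbut-2-enal | CC(C)=CC=O | starting material
2 | tert-butyldimethyl(prop-2-yn-1-yloxy)silane | C#CCO[Si](C)(C)C(C)(C)C | starting material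
3 | (4R)-1-[(tert-butyldimethylsilyl)oxy]-6-methylhept-5-en-2-yn-4-ol | O[C@H](C=C(C)C)C#CCO[Si](C)(C)C(C)(C)C | intermediate
4 | sodium salt of the cyclic alkenyl(alkoxy)bis(2-methoxyethoxy)aluminate (2,5-dihydro-1,2-oxaluminol-2-uide; carbinol configuration as in 3) | [Na+].COCCO[Al-]1(OCCOC)O[C@H](C=C(C)C)C=C1CO[Si](C)(C)C(C)(C)C | intermediate
5 | (2Z,4R)-1-[(tert-butyldimethylsilyl)oxy]-2-iodo-6-methylhepta-2,5-dien-4-ol | O[C@H](C=C(C)C)/C=C(\I)CO[Si](C)(C)C(C)(C)C | intermediate
6 | tert-butyl{[(2Z,4R)-2-iodo-4-[(4-methoxyphenyl)methoxy]-6-methylhepta-2,5-dien-1-yl]oxy}dimethylsilane | COc1ccc(CO[C@H](C=C(C)C)/C=C(\I)CO[Si](C)(C)C(C)(C)C)cc1 | intermediate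
7 | tert-butyl{[(2Z,4S,5RS)-5-chloro-2-iodo-4-[(4-methoxyphenyl)methoxy]-6-methylhepta-2,6-dien-1-yl]oxy}dimethylsilane | COc1ccc(CO[C@H](C(Cl)C(C)=C)/C=C(\I)CO[Si](C)(C)C(C)(C)C)cc1 | intermediate
8 | glyoxal (ethanedial) | O=CC=O | starting material
9 | dichloro[(2E,4R,5Z)-7-[(tert-butyldimethylsilyl)oxy]-6-iodo-4-[(4-methoxyphenyl)methoxy]-2-methylhepta-2,5-dien-1-yl]chromium | COc1ccc(CO[C@H](/C=C(\C)C[Cr](Cl)Cl)/C=C(\I)CO[Si](C)(C)C(C)(C)C)cc1 | intermediate
10 | (2R,3R,4R,5Z)-7-[(tert-butyldimethylsilyl)oxy]-2-hydroxy-6-iodo-4-[(4-methoxyphenyl)methoxy]-3-(prop-1-en-2-yl)hept-5-enal (present as its chromium(III) alkoxide) | O=C[C@H](O)[C@@H](C(C)=C)[C@@H](OCc1ccc(OC)cc1)/C=C(\I)CO[Si](C)(C)C(C)(C)C | intermediate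
11 | (1R,2RS,5S,6R)-3-{[(tert-butyldimethylsilyl)oxy]methyl}-5-[(4-methoxyphenyl)methoxy]-6-(prop-1-en-2-yl)cyclohex-3-ene-1,2-diol | COc1ccc(CO[C@H]2C=C(CO[Si](C)(C)C(C)(C)C)C(O)[C@H](O)[C@H]2C(C)=C)cc1 | intermediate
12 | (4S,5R,6R)-2-{[(tert-butyldimethylsilyl)oxy]methyl}-6-hydroxy-4-[(4-methoxyphenyl)methoxy]-5-(prop-1-en-2-yl)cyclohex-2-en-1-one | COc1ccc(CO[C@H]2C=C(CO[Si](C)(C)C(C)(C)C)C(=O)[C@H](O)[C@H]2C(C)=C)cc1 | intermediate
13 | 2-[(tert-butyldimethylsilyl)oxy]acetaldehyde | O=CCO[Si](C)(C)C(C)(C)C | starting material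
14 | ethyl 2-(triphenyl-λ5-phosphanylidene)propanoate | CCOC(=O)C(C)=P(c1ccccc1)(c1ccccc1)c1ccccc1 | starting material
15 | ethyl (2E)-4-[(tert-butyldimethylsilyl)oxy]-2-methylbut-2-enoate | CCOC(=O)/C(C)=C/CO[Si](C)(C)C(C)(C)C | intermediate
16 | (2E)-4-[(tert-butyldimethylsilyl)oxy]-2-methylbut-2-enoic acid | OC(=O)/C(C)=C/CO[Si](C)(C)C(C)(C)C | intermediate
17 | (1R,5S,6S)-3-{[(tert-butyldimethylsilyl)oxy]methyl}-5-[(4-methoxyphenyl)methoxy]-2-oxo-6-(prop-1-en-2-yl)cyclohex-3-en-1-yl (2E)-4-[(tert-butyldimethylsilyl)oxy]-2-methylbut-2-enoate | COc1ccc(CO[C@H]2C=C(CO[Si](C)(C)C(C)(C)C)C(=O)[C@H](OC(=O)/C(C)=C/CO[Si](C)(C)C(C)(C)C)[C@H]2C(C)=C)cc1 | intermediate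
18 | (1R,5S,6S)-3-{[(tert-butyldimethylsilyl)oxy]methyl}-5-[(4-methoxyphenyl)methoxy]-2-oxo-6-(propan-2-yl)cyclohex-3-en-1-yl (2E)-4-[(tert-butyldimethylsilyl)oxy]-2-methylbut-2-enoate | COc1ccc(CO[C@H]2C=C(CO[Si](C)(C)C(C)(C)C)C(=O)[C@H](OC(=O)/C(C)=C/CO[Si](C)(C)C(C)(C)C)[C@H]2C(C)C)cc1 | intermediate
19 | (1R,5S,6S)-3-{[(tert-butyldimethylsilyl)oxy]methyl}-5-hydroxy-2-oxo-6-(propan-2-yl)cyclohex-3-en-1-yl (2E)-4-[(tert-butyldimethylsilyl)oxy]-2-methylbut-2-enoate | O[C@H]1C=C(CO[Si](C)(C)C(C)(C)C)C(=O)[C@H](OC(=O)/C(C)=C/CO[Si](C)(C)C(C)(C)C)[C@H]1C(C)C | intermediate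
20 | (1S,5R,6S)-5-{[(2E)-4-[(tert-butyldimethylsilyl)oxy]-2-methylbut-2-enoyl]oxy}-3-{[(tert-butyldimethylsilyl)oxy]methyl}-4-oxo-6-(propan-2-yl)cyclohex-2-en-1-yl propanoate | CCC(=O)O[C@H]1C=C(CO[Si](C)(C)C(C)(C)C)C(=O)[C@H](OC(=O)/C(C)=C/CO[Si](C)(C)C(C)(C)C)[C@H]1C(C)C | intermediate
21 | (1S,5R,6S)-5-{[(2E)-4-hydroxy-2-methylbut-2-enoyl]oxy}-3-(hydroxymethyl)-4-oxo-6-(propan-2-yl)cyclohex-2-en-1-yl propanoate (CNP0285949.1) | CCC(=O)O[C@H]1C=C(CO)C(=O)[C@H](OC(=O)/C(C)=C/CO)[C@H]1C(C)C | target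

**Step count.** Total: 13 steps. Longest linear sequence: 11 steps (steps 1–6 and 9–13); steps 7–8 make the side-chain acid.

**Steps most likely to fail**

Step 5 (key step). Chromium(II) may reduce or oligomerise glyoxal, or the allylchromium may undergo 1,4-elimination of the C4 ether, before the C5–C6 bond forms; the facial selectivity at C5 may also be low. The fallback sets out from chloride 7. Copper-catalysed SN2′ borylation (B2pin2, CuCl, Xantphos, KOt-Bu, THF) would convert 7 into the (E)-allylboronate 2-[(2E,4R,5Z)-7-[(tert-butyldimethylsilyl)oxy]-6-iodo-4-[(4-methoxyphenyl)methoxy]-2-methylhepta-2,5-dien-1-yl]-4,4,5,5-tetramethyl-1,3,2-dioxaborolane F1, a configurationally defined and non-reducing allyl donor. F1 should add to glyoxal without any metal through a closed chair transition state to give 10 as its boronate. Excess glyoxal is then removed under vacuum and the remaining aldehyde is closed onto the alkenyl iodide under standard Ni/Cr conditions. The sequence comes back to the route at diol 11.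

Step 4. The electrophilic selenium and chlorine species may attack the anisyl ring or the iodoalkene instead of the isopropylidene group, or the PMB ether may be lost. The fallback sets out from 6. Allylic hydroxylation of the (E)-methyl group with catalytic SeO2 and t-BuOOH would give (2E,4R,5Z)-7-[(tert-butyldimethylsilyl)oxy]-6-iodo-4-[(4-methoxyphenyl)methoxy]-2-methylhepta-2,5-dien-1-ol F2. Appel bromination (CBr4, PPh3) would then give the primary allylic bromide tert-butyl{[(2Z,4R,5E)-7-bromo-2-iodo-4-[(4-methoxyphenyl)methoxy]-6-methylhepta-2,5-dien-1-yl]oxy}dimethylsilane F3. F3 enters step 5 in place of 7, is reduced to the same allylchromium 9, and the route is rejoined at 11.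

Step 6. MnO2 may cleave the vicinal diol, over-oxidise the α-hydroxy ketone product, or leave the slower C1 epimer unreacted. The fallback sets out from 7 and avoids the diol by bringing C1 in at the carboxyl oxidation level. Indium-mediated Barbier allylation of ethyl glyoxylate (In, NaI, DMF) would give ethyl (2R,3R,4R,5Z)-7-[(tert-butyldimethylsilyl)oxy]-2-hydroxy-6-iodo-4-[(4-methoxyphenyl)methoxy]-3-(prop-1-en-2-yl)hept-5-enoate F4. Deprotonation of the hydroxyl and iodine–lithium exchange (t-BuLi, THF, −78 °C), followed by 6-exo-trig attack of the alkenyllithium on the ester, should close the ring directly to the hydroxy enone. The sequence comes back to the route at 12.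

Further compounds
F1 | step 5 | 2-[(2E,4R,5Z)-7-[(tert-butyldimethylsilyl)oxy]-6-iodo-4-[(4-methoxyphenyl)methoxy]-2-methylhepta-2,5-dien-1-yl]-4,4,5,5-tetramethyl-1,3,2-dioxaborolane | COc1ccc(CO[C@H](/C=C(\C)CB2OC(C)(C)C(C)(C)O2)/C=C(\I)CO[Si](C)(C)C(C)(C)C)cc1
F2 | step 4 | (2E,4R,5Z)-7-[(tert-butyldimethylsilyl)oxy]-6-iodo-4-[(4-methoxyphenyl)methoxy]-2-methylhepta-2,5-dien-1-ol | COc1ccc(CO[C@H](/C=C(\C)CO)/C=C(\I)CO[Si](C)(C)C(C)(C)C)cc1
F3 | step 4 | tert-butyl{[(2Z,4R,5E)-7-bromo-2-iodo-4-[(4-methoxyphenyl)methoxy]-6-methylhepta-2,5-dien-1-yl]oxy}dimethylsilane | COc1ccc(CO[C@H](/C=C(\C)CBr)/C=C(\I)CO[Si](C)(C)C(C)(C)C)cc1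
F4 | step 6 | ethyl (2R,3R,4R,5Z)-7-[(tert-butyldimethylsilyl)oxy]-2-hydroxy-6-iodo-4-[(4-methoxyphenyl)methoxy]-3-(prop-1-en-2-yl)hept-5-enoate | CCOC(=O)[C@H](O)[C@@H](C(C)=C)[C@@H](OCc1ccc(OC)cc1)/C=C(\I)CO[Si](C)(C)C(C)(C)C
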